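**Retrosynthetic overview**

- The ring arc C4–C5(OMe)=C6–C1(=O), together with the oxygen on C4, is a 5,5-disubstituted methyl tetronate (4-methoxyfuran-2(5H)-one) whose ring oxygen sits on C4. The target is therefore traced back, through O-methylation of C4–OH and desilylation, to vinyl iodide 25: a C2 vinyllithium attacks the lactone carbonyl C1, forms C1–C2, opens the lactone and closes the cyclohexa-2,5-dienone.
- 25 comes from tetronate aldehyde 20 by a Z-selective iodo-ylide Wittig reaction (C3=C2 with the allyl group), and the tetronate from α-hydroxy ester 15 and Ph3P=C=C=O.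
- 15 comes from diol 12, made by Me2CuLi opening (inversion at Cα) of epoxy alcohol 11; Sharpless epoxidation of allylic alcohol 10 sets C4 and Cα; 10 comes from arylacetaldehyde 4 (from eugenol) and ylide 8.
- Ring order: oxirane (carries both stereocentres), then the tetronate lactone, then the carbocycle that replaces it.

Key step: step 14

Remark: ring atoms are numbered C1 (C=O), C2 (allyl), C3, C4 (quaternary), C5 (OMe), C6, with Cα the side-chain methine; TBS = tert-butyldimethylsilyl; the Wittig reaction of step 4 is assumed to give mainly the E-enoate, as α-substituted ester ylides normally do, any Z-isomer being removed by chromatography.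

**Route**

Step 1
Reactants: 1 eugenol (4-allyl-2-methoxyphenol)
Product: 2 tert-butyl(4-allyl-2-methoxyphenoxy)dimethylsilane
Conditions: TBSCl, imidazole, DMF, rt
Reagents that add atoms: tert-butyldimethylsilyl chloride, CC(C)(C)[Si](C)(C)Cl
Why: Silyl ether formation on the phenol is routine and masks the only acidic proton with a group that should survive every later reagent until fluoride.

Step 2
Reactants: 2 tert-butyl(4-allyl-2-methoxyphenoxy)dimethylsilane
Product: 4 2-[4-(TBSO)-3-methoxyphenyl]acetaldehyde, via secondary ozonide 3 (not isolated)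
Conditions: O3, CH2Cl2, −78 °C (stopped at the end point); then PPh3, −78 °C → rt
Reagents that add atoms: ozone, [O-][O+]=O
Why: Ozonolysis with reductive work-up cleaves the terminal alkene, which should react faster than the arene, to the arylacetaldehyde, used crude.

Step 3
Reactants: 5 methyl (triphenylphosphoranylidene)acetate; 6 benzyl chloromethyl ether
Product: 8 methyl 3-(benzyloxy)-2-(triphenylphosphoranylidene)propanoate, via phosphonium chloride 7 (not isolated)
Conditions: CH2Cl2, 0 °C → rt; then aq. NaOH, 0 °C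
Reagents that add atoms: none
Why: C-alkylation of a stabilised phosphorus ylide by a reactive α-chloro ether gives the phosphonium salt, which aqueous base deprotonates to the α-substituted stabilised ylide.

Step 4
Reactants: 4 2-[4-(TBSO)-3-methoxyphenyl]acetaldehyde; 8 methyl 3-(benzyloxy)-2-(triphenylphosphoranylidene)propanoate
Product: 9 methyl (2E)-2-[(benzyloxy)methyl]-4-[4-(TBSO)-3-methoxyphenyl]but-2-enoate
Conditions: CH2Cl2, rt → 40 °C
Reagents that add atoms: none
Why: Wittig olefination with an α-substituted ester ylide under neutral conditions should place the ester trans to the arylmethyl group without enolising the arylacetaldehyde.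

Step 5
Reactants: 9 methyl (2E)-2-[(benzyloxy)methyl]-4-[4-(TBSO)-3-methoxyphenyl]but-2-enoate
Product: 10 (2Z)-2-[(benzyloxy)methyl]-4-[4-(TBSO)-3-methoxyphenyl]but-2-en-1-ol
Conditions: i-Bu2AlH, CH2Cl2, −78 °C; aq. KNaC4H4O6 (tartrate)
Reagents that add atoms: none
Why: Hydride 1,2-reduction of the enoate gives the allylic alcohol with the alkene geometry unchanged (the descriptor becomes Z only because CH2OBn now outranks CH2OH).

Step 6
Reactants: 10 (2Z)-2-[(benzyloxy)methyl]-4-[4-(TBSO)-3-methoxyphenyl]but-2-en-1-ol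
Product: 11 {(2R,3S)-2-[(benzyloxy)methyl]-3-[4-(TBSO)-3-methoxybenzyl]oxiran-2-yl}methanol
Conditions: Ti(OiPr)4 (cat.), L-(+)-diethyl tartrate (cat.), t-BuOOH, 4 Å molecular sieves, CH2Cl2, −20 °C
Reagents that add atoms: tert-butyl hydroperoxide, CC(C)(C)OO
Why: Sharpless asymmetric epoxidation directed by the free hydroxyl, with L-(+)-tartrate delivering oxygen in the sense that gives 2S,3S epoxides from E-allylic alcohols (read here as 2R,3S because CH2OBn outranks CH2OH), sets the future C4 and the centre to be inverted at Cα.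

Step 7
Reactants: 11 {(2R,3S)-2-[(benzyloxy)methyl]-3-[4-(TBSO)-3-methoxybenzyl]oxiran-2-yl}methanol
Product: 12 (2R,3R)-2-[(benzyloxy)methyl]-3-methyl-4-[4-(TBSO)-3-methoxyphenyl]butane-1,2-diol
Conditions: Me2CuLi (from CuI and MeLi), Et2O, −40 → 0 °C; then aq. NH4Cl
Reagents that add atoms: lithium dimethylcuprate, [Li+].C[Cu-]C
Why: SN2 epoxide opening by the Gilman cuprate at the less substituted C3 with inversion sets the methyl-bearing Cα and frees the tertiary hydroxyl on the future C4, whose configuration is untouched.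

Step 8
Reactants: 12 (2R,3R)-2-[(benzyloxy)methyl]-3-methyl-4-[4-(TBSO)-3-methoxyphenyl]butane-1,2-diol
Product: 14 (2S,3R)-2-[(benzyloxy)methyl]-2-hydroxy-3-methyl-4-[4-(TBSO)-3-methoxyphenyl]butanoic acid, via hydroxy aldehyde 13 (not isolated)
Conditions: TEMPO (cat.), NaClO2, NaOCl (cat.), MeCN–phosphate buffer (pH 6.7), 35 °C
Reagents that add atoms: sodium chlorite, [Na+].[O-]Cl=O
Why: Nitroxyl-catalysed oxidation with chlorite as terminal oxidant takes the primary alcohol through the aldehyde to the acid, leaves the tertiary alcohol alone and should avoid glycol cleavage and chlorination of the arene.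

Step 9
Reactants: 14 (2S,3R)-2-[(benzyloxy)methyl]-2-hydroxy-3-methyl-4-[4-(TBSO)-3-methoxyphenyl]butanoic acid
Product: 15 methyl (2S,3R)-2-[(benzyloxy)methyl]-2-hydroxy-3-methyl-4-[4-(TBSO)-3-methoxyphenyl]butanoate
Conditions: Me3SiCHN2, toluene–MeOH, 0 °C → rt
Reagents that add atoms: (trimethylsilyl)diazomethane, C[Si](C)(C)C=[N+]=[N-]
Why: Esterification with a diazoalkane is neutral, so the aryl silyl ether and the tertiary alcohol are left alone.

Step 10
Reactants: 15 methyl (2S,3R)-2-[(benzyloxy)methyl]-2-hydroxy-3-methyl-4-[4-(TBSO)-3-methoxyphenyl]butanoate; 16 (triphenylphosphoranylidene)ketene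
Product: 18 (5S)-5-[(benzyloxy)methyl]-4-methoxy-5-{(2R)-1-[4-(TBSO)-3-methoxyphenyl]propan-2-yl}furan-2(5H)-one, via acyl ylide 17 (not isolated)
Conditions: toluene, reflux, PhCO2H (cat.)
Reagents that add atoms: none
Why: The tertiary hydroxyl adds to the ketene C=C to give an acyl ylide, which closes onto the neighbouring methyl ester by intramolecular Wittig olefination (5-exo-trig) to give the methyl tetronate with the enol-ether methyl already in place and the quaternary centre untouched.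

Step 11
Reactants: 18 (5S)-5-[(benzyloxy)methyl]-4-methoxy-5-{(2R)-1-[4-(TBSO)-3-methoxyphenyl]propan-2-yl}furan-2(5H)-one
Product: 19 (5S)-5-(hydroxymethyl)-4-methoxy-5-{(2R)-1-[4-(TBSO)-3-methoxyphenyl]propan-2-yl}furan-2(5H)-one
Conditions: H2 (1 atm), Pd/C, EtOAc, rt
Reagents that add atoms: none
Why: Hydrogenolysis of the benzyl ether; the push–pull tetronate alkene and the aryl silyl ether should be inert at this pressure.

Step 12
Reactants: 19 (5S)-5-(hydroxymethyl)-4-methoxy-5-{(2R)-1-[4-(TBSO)-3-methoxyphenyl]propan-2-yl}furan-2(5H)-one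
Product: 20 (2R)-3-methoxy-5-oxo-2-{(2R)-1-[4-(TBSO)-3-methoxyphenyl]propan-2-yl}-2,5-dihydrofuran-2-carbaldehyde
Conditions: Dess–Martin periodinane, CH2Cl2, 0 °C → rt
Reagents that add atoms: none
Why: Dess–Martin oxidation of the primary alcohol gives an aldehyde that has no α-hydrogen and cannot epimerise (the descriptor changes by priority only).

Step 13
Reactants: 20 (2R)-3-methoxy-5-oxo-2-{(2R)-1-[4-(TBSO)-3-methoxyphenyl]propan-2-yl}-2,5-dihydrofuran-2-carbaldehyde; 21 (but-3-en-1-yl)triphenylphosphonium bromide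
Product: 25 (5S)-5-[(1Z)-2-iodopenta-1,4-dien-1-yl]-4-methoxy-5-{(2R)-1-[4-(TBSO)-3-methoxyphenyl]propan-2-yl}furan-2(5H)-one, via butenylidene ylide 22 (not isolated), via iodophosphonium iodide 23 (not isolated), via iodo ylide 24 (not isolated)
Conditions: 21, n-BuLi, THF, rt; I2, −78 °C; NaN(SiMe3)2, −78 → −20 °C; then 20, −78 °C → rt
Reagents that add atoms: iodine, II
Why: Z-selective iodo-olefination (Wittig reaction of an α-iodo ylide, Stork–Zhao type): the ylide is iodinated, deprotonated again and condensed with the aldehyde, which should place iodine cis to the quaternary carbon.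

Step 14
Reactants: 25 (5S)-5-[(1Z)-2-iodopenta-1,4-dien-1-yl]-4-methoxy-5-{(2R)-1-[4-(TBSO)-3-methoxyphenyl]propan-2-yl}furan-2(5H)-one
Product: 29 (4S)-2-allyl-4-hydroxy-5-methoxy-4-{(2R)-1-[4-(TBSO)-3-methoxyphenyl]propan-2-yl}cyclohexa-2,5-dien-1-one, via vinyllithium 26 (not isolated), via oxabicyclic alkoxide 27 (not isolated), via lithium quinolate 28 (not isolated)
Conditions: t-BuLi (2.1 equiv), THF–Et2O–pentane, −100 → −78 °C; then aq. NH4Cl
Reagents that add atoms: none
Why: Proposed new method: iodine–lithium exchange with t-BuLi at −100 °C is expected to outrun addition to the vinylogous carbonate carbonyl; vinyllithium 26 has its carbanionic C2 cis to C4 and so within reach of the lactone carbonyl C1, attacks it to form the C1–C2 bond and the bridged alkoxide 27, and this tetrahedral intermediate collapses by cleaving C1–O7, leaving the former ring oxygen on C4 as the alkoxide of dienone 28. The closest known reaction type is the Parham cyclisation (halogen–lithium exchange, then intramolecular acylation of the organolithium by an ester or lactone); an acyl transfer that converts a tetronate into a carbocycle is not established. The six-membered carbocycle closes in a 6-exo-trig mode (the carbonyl oxygen is exocyclic to the new ring), and the strain of the 7-oxabicyclo[2.2.1]heptadiene is released at once by the ring opening. No stereocentre is created, and C4 keeps its configuration because the only bond broken at the lactone is the acyl C1–O7 bond and C4 bears no hydrogen. The step needs iodine cis to C4, which step 13 supplies, and exchange and intramolecular acylation must be faster than proton transfer from C6–H or the doubly allylic CH2, which the low temperature and the proximity of carbanion and carbonyl should secure.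

Step 15
Reactants: 29 (4S)-2-allyl-4-hydroxy-5-methoxy-4-{(2R)-1-[4-(TBSO)-3-methoxyphenyl]propan-2-yl}cyclohexa-2,5-dien-1-one
Product: 31 (4S)-2-allyl-4,5-dimethoxy-4-{(2R)-1-[4-(TBSO)-3-methoxyphenyl]propan-2-yl}cyclohexa-2,5-dien-1-one, via potassium alkoxide 30 (not isolated)
Conditions: KN(SiMe3)2, THF, −78 °C; MeOTf, −78 → −40 °C
Reagents that add atoms: methyl trifluoromethanesulfonate, COS(=O)(=O)C(F)(F)F
Why: Williamson-type O-methylation of the tertiary alkoxide, which is far more nucleophilic than the dienone oxygen, on a dienone that has no enolisable α-hydrogen.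

Step 16
Reactants: 31 (4S)-2-allyl-4,5-dimethoxy-4-{(2R)-1-[4-(TBSO)-3-methoxyphenyl]propan-2-yl}cyclohexa-2,5-dien-1-one
Product: 32 (4S)-2-allyl-4-[(2R)-1-(4-hydroxy-3-methoxyphenyl)propan-2-yl]-4,5-dimethoxycyclohexa-2,5-dien-1-one (CNP0370214.1)
Conditions: Bu4NF, AcOH, THF, 0 °C
Reagents that add atoms: none
Why: Fluoride cleavage of the aryl silyl ether (desilylation), buffered with acetic acid so that phenoxide does not build up beside the dienone; no stereocentre is touched.

**Compound list**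

1 | eugenol (4-allyl-2-methoxyphenol) | C=CCc1ccc(O)c(OC)c1 | starting material
2 | tert-butyl(4-allyl-2-methoxyphenoxy)dimethylsilane | C=CCc1ccc(O[Si](C)(C)C(C)(C)C)c(OC)c1 | intermediate
3 | 3-[4-(TBSO)-3-methoxybenzyl]-1,2,4-trioxolane (secondary ozonide) | C1(Cc2ccc(O[Si](C)(C)C(C)(C)C)c(OC)c2)OCOO1 | intermediate
4 | 2-[4-(TBSO)-3-methoxyphenyl]acetaldehyde | O=CCc1ccc(O[Si](C)(C)C(C)(C)C)c(OC)c1 | intermediate
5 | methyl (triphenylphosphoranylidene)acetate | COC(=O)C=P(c1ccccc1)(c1ccccc1)c1ccccc1 | starting material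
6 | benzyl chloromethyl ether | ClCOCc1ccccc1 | starting material
7 | [3-(benzyloxy)-1-methoxy-1-oxopropan-2-yl]triphenylphosphonium chloride | COC(=O)C(COCc1ccccc1)[P+](c1ccccc1)(c1ccccc1)c1ccccc1.[Cl-] | intermediate
8 | methyl 3-(benzyloxy)-2-(triphenylphosphoranylidene)propanoate | COC(=O)C(COCc1ccccc1)=P(c1ccccc1)(c1ccccc1)c1ccccc1 | intermediate
9 | methyl (2E)-2-[(benzyloxy)methyl]-4-[4-(TBSO)-3-methoxyphenyl]but-2-enoate | COC(=O)/C(COCc1ccccc1)=C/Cc1ccc(O[Si](C)(C)C(C)(C)C)c(OC)c1 | intermediate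
10 | (2Z)-2-[(benzyloxy)methyl]-4-[4-(TBSO)-3-methoxyphenyl]but-2-en-1-ol | OC/C(COCc1ccccc1)=C/Cc1ccc(O[Si](C)(C)C(C)(C)C)c(OC)c1 | intermediate
11 | {(2R,3S)-2-[(benzyloxy)methyl]-3-[4-(TBSO)-3-methoxybenzyl]oxiran-2-yl}methanol | OC[C@]1(COCc2ccccc2)O[C@H]1Cc1ccc(O[Si](C)(C)C(C)(C)C)c(OC)c1 | intermediate
12 | (2R,3R)-2-[(benzyloxy)methyl]-3-methyl-4-[4-(TBSO)-3-methoxyphenyl]butane-1,2-diol | OC[C@@](O)(COCc1ccccc1)[C@H](C)Cc1ccc(O[Si](C)(C)C(C)(C)C)c(OC)c1 | intermediate
13 | (2S,3R)-2-[(benzyloxy)methyl]-2-hydroxy-3-methyl-4-[4-(TBSO)-3-methoxyphenyl]butanal | O=C[C@@](O)(COCc1ccccc1)[C@H](C)Cc1ccc(O[Si](C)(C)C(C)(C)C)c(OC)c1 | intermediate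
14 | (2S,3R)-2-[(benzyloxy)methyl]-2-hydroxy-3-methyl-4-[4-(TBSO)-3-methoxyphenyl]butanoic acid | OC(=O)[C@@](O)(COCc1ccccc1)[C@H](C)Cc1ccc(O[Si](C)(C)C(C)(C)C)c(OC)c1 | intermediate
15 | methyl (2S,3R)-2-[(benzyloxy)methyl]-2-hydroxy-3-methyl-4-[4-(TBSO)-3-methoxyphenyl]butanoate | COC(=O)[C@@](O)(COCc1ccccc1)[C@H](C)Cc1ccc(O[Si](C)(C)C(C)(C)C)c(OC)c1 | intermediate
16 | (triphenylphosphoranylidene)ketene | O=C=C=P(c1ccccc1)(c1ccccc1)c1ccccc1 | starting material
17 | methyl (2S,3R)-2-[(benzyloxy)methyl]-3-methyl-4-[4-(TBSO)-3-methoxyphenyl]-2-{[(triphenylphosphoranylidene)acetyl]oxy}butanoate (acyl ylide) | COC(=O)[C@@](OC(=O)C=P(c1ccccc1)(c1ccccc1)c1ccccc1)(COCc1ccccc1)[C@H](C)Cc1ccc(O[Si](C)(C)C(C)(C)C)c(OC)c1 | intermediate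
18 | (5S)-5-[(benzyloxy)methyl]-4-methoxy-5-{(2R)-1-[4-(TBSO)-3-methoxyphenyl]propan-2-yl}furan-2(5H)-one | COC1=CC(=O)O[C@]1(COCc1ccccc1)[C@H](C)Cc1ccc(O[Si](C)(C)C(C)(C)C)c(OC)c1 | intermediate
19 | (5S)-5-(hydroxymethyl)-4-methoxy-5-{(2R)-1-[4-(TBSO)-3-methoxyphenyl]propan-2-yl}furan-2(5H)-one | COC1=CC(=O)O[C@]1(CO)[C@H](C)Cc1ccc(O[Si](C)(C)C(C)(C)C)c(OC)c1 | intermediate
20 | (2R)-3-methoxy-5-oxo-2-{(2R)-1-[4-(TBSO)-3-methoxyphenyl]propan-2-yl}-2,5-dihydrofuran-2-carbaldehyde | COC1=CC(=O)O[C@]1(C=O)[C@H](C)Cc1ccc(O[Si](C)(C)C(C)(C)C)c(OC)c1 | intermediate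
21 | (but-3-en-1-yl)triphenylphosphonium bromide | C=CCC[P+](c1ccccc1)(c1ccccc1)c1ccccc1.[Br-] | starting material
22 | (but-3-en-1-ylidene)triphenylphosphorane | C=CCC=P(c1ccccc1)(c1ccccc1)c1ccccc1 | intermediate
23 | (1-iodobut-3-en-1-yl)triphenylphosphonium iodide | C=CCC(I)[P+](c1ccccc1)(c1ccccc1)c1ccccc1.[I-] | intermediate
24 | (1-iodobut-3-en-1-ylidene)triphenylphosphorane | C=CCC(I)=P(c1ccccc1)(c1ccccc1)c1ccccc1 | intermediate
25 | (5S)-5-[(1Z)-2-iodopenta-1,4-dien-1-yl]-4-methoxy-5-{(2R)-1-[4-(TBSO)-3-methoxyphenyl]propan-2-yl}furan-2(5H)-one | COC1=CC(=O)O[C@]1(/C=C(\I)CC=C)[C@H](C)Cc1ccc(O[Si](C)(C)C(C)(C)C)c(OC)c1 | intermediate (key-step precursor)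
26 | vinyllithium from 25 (lithium in place of iodine, cis to the quaternary carbon) | COC1=CC(=O)O[C@]1(/C=C(\[Li])CC=C)[C@H](C)Cc1ccc(O[Si](C)(C)C(C)(C)C)c(OC)c1 | intermediate
27 | lithium 2-allyl-5-methoxy-4-{(2R)-1-[4-(TBSO)-3-methoxyphenyl]propan-2-yl}-7-oxabicyclo[2.2.1]hepta-2,5-dien-1-olate (C4 as in 25) | [Li+].[O-][C@@]12O[C@@](C=C1CC=C)(C(OC)=C2)[C@H](C)Cc1ccc(O[Si](C)(C)C(C)(C)C)c(OC)c1 | intermediate
28 | lithium alkoxide of 29 | C=CCC1=C[C@@]([O-])([C@H](C)Cc2ccc(O[Si](C)(C)C(C)(C)C)c(OC)c2)C(OC)=CC1=O.[Li+] | intermediate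
29 | (4S)-2-allyl-4-hydroxy-5-methoxy-4-{(2R)-1-[4-(TBSO)-3-methoxyphenyl]propan-2-yl}cyclohexa-2,5-dien-1-one | C=CCC1=C[C@@](O)([C@H](C)Cc2ccc(O[Si](C)(C)C(C)(C)C)c(OC)c2)C(OC)=CC1=O | intermediate (key-step product)
30 | potassium alkoxide of 29 | C=CCC1=C[C@@]([O-])([C@H](C)Cc2ccc(O[Si](C)(C)C(C)(C)C)c(OC)c2)C(OC)=CC1=O.[K+] | intermediate
31 | (4S)-2-allyl-4,5-dimethoxy-4-{(2R)-1-[4-(TBSO)-3-methoxyphenyl]propan-2-yl}cyclohexa-2,5-dien-1-one | C=CCC1=C[C@@](OC)([C@H](C)Cc2ccc(O[Si](C)(C)C(C)(C)C)c(OC)c2)C(OC)=CC1=O | intermediate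
32 | (4S)-2-allyl-4-[(2R)-1-(4-hydroxy-3-methoxyphenyl)propan-2-yl]-4,5-dimethoxycyclohexa-2,5-dien-1-one | C=CCC1=C[C@@](OC)([C@H](C)Cc2ccc(O)c(OC)c2)C(OC)=CC1=O | target

**Step count**

Total steps: 16. Longest linear sequence: 15 (steps 1, 2 and 4–16; step 3 makes ylide 8 on a side branch).

**Steps most likely to fail**

Step 14 (new method). What may go wrong: proton transfer to the vinyllithium from C6–H or from the doubly allylic CH2, addition of t-BuLi to the lactone before exchange, or failure to reach the strained bridged transition state. The fallback sets out from 25 and uses established reaction types. The lactone is reduced with i-Bu2AlH (CH2Cl2, −78 °C) to the lactol (5S)-5-[(1Z)-2-iodopenta-1,4-dien-1-yl]-4-methoxy-5-{(2R)-1-[4-(TBSO)-3-methoxyphenyl]propan-2-yl}-2,5-dihydrofuran-2-ol F1, which equilibrates with its open (Z)-hydroxy enal form. An intramolecular Nozaki–Hiyama–Kishi reaction (CrCl2, NiCl2 cat., DMF, rt) of the vinyl iodide onto that aldehyde closes the carbocycle as (4S)-2-allyl-5-methoxy-4-{(2R)-1-[4-(TBSO)-3-methoxyphenyl]propan-2-yl}cyclohexa-2,5-diene-1,4-diol F2, a mixture of carbinol epimers. Oxidation of the secondary bis-allylic alcohol with MnO2 (CH2Cl2) removes that centre and gives 29, where the route is rejoined.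

Step 13. What may go wrong: slow condensation of the iodo ylide with the hindered neopentyl-type aldehyde, decomposition of the ylide and erosion of Z-selectivity. The fallback sets out from 20. Dibromo-olefination (CBr4, PPh3, CH2Cl2, 0 °C) gives (5S)-5-(2,2-dibromoethenyl)-4-methoxy-5-{(2R)-1-[4-(TBSO)-3-methoxyphenyl]propan-2-yl}furan-2(5H)-one F3. A site-selective Stille coupling with allyltributylstannane (Pd2(dba)3, tri(2-furyl)phosphine, toluene, heat) replaces the bromine trans to the quaternary carbon and gives (5S)-5-[(1Z)-2-bromopenta-1,4-dien-1-yl]-4-methoxy-5-{(2R)-1-[4-(TBSO)-3-methoxyphenyl]propan-2-yl}furan-2(5H)-one F4. Copper-catalysed halogen exchange (CuI, NaI, N,N'-dimethylethylenediamine, dioxane, heat), which retains alkene geometry, returns to the route at 25.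

Step 10. What may go wrong: sluggish addition of the hindered tertiary hydroxyl to the ketenylidene phosphorane, with thermal decomposition of the reagent competing. The fallback sets out from 15. O-Acetylation (Ac2O, Sc(OTf)3 cat., MeCN) gives methyl (2S,3R)-2-acetoxy-2-[(benzyloxy)methyl]-3-methyl-4-[4-(TBSO)-3-methoxyphenyl]butanoate F5. Dieckmann cyclisation (LiN(SiMe3)2, THF, −78 → 0 °C) gives the tetronic acid (5S)-5-[(benzyloxy)methyl]-4-hydroxy-5-{(2R)-1-[4-(TBSO)-3-methoxyphenyl]propan-2-yl}furan-2(5H)-one F6. Mitsunobu O-methylation (MeOH, PPh3, diisopropyl azodicarboxylate, THF) of the 4-hydroxyl returns to the route at 18.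

**Further compounds**

F1 | step 14 | (5S)-5-[(1Z)-2-iodopenta-1,4-dien-1-yl]-4-methoxy-5-{(2R)-1-[4-(TBSO)-3-methoxyphenyl]propan-2-yl}-2,5-dihydrofuran-2-ol | COC1=CC(O)O[C@]1(/C=C(\I)CC=C)[C@H](C)Cc1ccc(O[Si](C)(C)C(C)(C)C)c(OC)c1
F2 | step 14 | (4S)-2-allyl-5-methoxy-4-{(2R)-1-[4-(TBSO)-3-methoxyphenyl]propan-2-yl}cyclohexa-2,5-diene-1,4-diol | C=CCC1=C[C@@](O)([C@H](C)Cc2ccc(O[Si](C)(C)C(C)(C)C)c(OC)c2)C(OC)=CC1O
F3 | step 13 | (5S)-5-(2,2-dibromoethenyl)-4-methoxy-5-{(2R)-1-[4-(TBSO)-3-methoxyphenyl]propan-2-yl}furan-2(5H)-one | COC1=CC(=O)O[C@]1(C=C(Br)Br)[C@H](C)Cc1ccc(O[Si](C)(C)C(C)(C)C)c(OC)c1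
F4 | step 13 | (5S)-5-[(1Z)-2-bromopenta-1,4-dien-1-yl]-4-methoxy-5-{(2R)-1-[4-(TBSO)-3-methoxyphenyl]propan-2-yl}furan-2(5H)-one | COC1=CC(=O)O[C@]1(/C=C(\Br)CC=C)[C@H](C)Cc1ccc(O[Si](C)(C)C(C)(C)C)c(OC)c1
F5 | step 10 | methyl (2S,3R)-2-acetoxy-2-[(benzyloxy)methyl]-3-methyl-4-[4-(TBSO)-3-methoxyphenyl]butanoate | COC(=O)[C@@](OC(C)=O)(COCc1ccccc1)[C@H](C)Cc1ccc(O[Si](C)(C)C(C)(C)C)c(OC)c1
F6 | step 10 | (5S)-5-[(benzyloxy)methyl]-4-hydroxy-5-{(2R)-1-[4-(TBSO)-3-methoxyphenyl]propan-2-yl}furan-2(5H)-one | OC1=CC(=O)O[C@]1(COCc1ccccc1)[C@H](C)Cc1ccc(O[Si](C)(C)C(C)(C)C)c(OC)c1
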